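**Retrosynthetic overview**

1. Cyclohexene atoms are lettered Ca (sp2 carbon with the 4-methylpent-3-enyl chain), Cb (=CH), Cc (CH–flavanone), Cd (CH–aroyl), Ce (CH–resorcinol ring), Cf (CH2). The ring is cut at Cb–Cc and Cf–Ca.
2. Enabling feature: Cc–Cd–Ce–Cf is a saturated four-carbon chain whose two ends flank the Ca=Cb double bond. Tied end to end it is a cyclobutanone with the carbonyl on Cc, and Ca/Cb are the two carbons of 6-methylhept-5-en-1-yne, inserted into the strained acyl–CH2 bond under zerovalent-nickel catalysis.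
3. The cyclobutanone comes from a keteniminium [2+2] cycloaddition with 2,4-diacetoxystyrene. A desymmetrising organocatalytic aldol with the prenylated benzaldehyde sets Ce and Cd; the aroyl group is carried as a silylated carbinol.
4. The carbonyl oxygen left on Cc after ring expansion becomes the leaving group: Luche reduction, then a cannabidiol-type Friedel–Crafts arylation with a (2S)-steppogenin derivative (C6, ortho to the chelated 5-OH) sets Cc trans to Cd. Carbinol oxidation and global deprotection finish the route.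
5. Ring order: the arenes and the chromanone ring are bought; the temporary cyclobutanone is made first; the cyclohexene is made last by two-carbon ring expansion.

Key step: step 9

Assumption: (2S)-steppogenin is taken as a commercial natural flavanone of defined configuration. The two carbinol centres that are destroyed later (the benzylic C–O carbon from step 6 and the allylic alcohol from step 10) are left undefined in names and SMILES.

**Route**

Step 1
Reactants: 1 4-hydroxybenzaldehyde; 2 1-bromo-3-methylbut-2-ene (prenyl bromide)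
Product: 3 4-hydroxy-3-(3-methylbut-2-en-1-yl)benzaldehyde
Conditions: KOH, H2O, rt
Reagents that add atoms: none
Why: Ortho C-alkylation of a phenoxide by an allylic bromide in water, where the protic medium favours C- over O-alkylation; the O-prenyl ether is expected as a separable by-product.

Step 2
Reactants: 3 4-hydroxy-3-(3-methylbut-2-en-1-yl)benzaldehyde
Product: 4 4-formyl-2-(3-methylbut-2-en-1-yl)phenyl acetate
Conditions: Ac2O, Et3N, DMAP (cat.), CH2Cl2, 0 °C
Reagents that add atoms: acetic anhydride, CC(=O)OC(C)=O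
Why: Standard phenol acetylation; the acetate also makes the aldehyde a better aldol acceptor and keeps this arene inert in the later Friedel–Crafts step.

Step 3
Reactants: 5 4-bromobenzene-1,3-diol
Product: 6 4-bromo-1,3-phenylene diacetate
Conditions: Ac2O, pyridine, 0 °C to rt
Reagents that add atoms: acetic anhydride, CC(=O)OC(C)=O
Why: Standard phenol acetylation.

Step 4
Reactants: 6 4-bromo-1,3-phenylene diacetate
Product: 7 4-ethenyl-1,3-phenylene diacetate (2,4-diacetoxystyrene)
Conditions: tributyl(vinyl)stannane, Pd(PPh3)4 (5 mol %), toluene, 100 °C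
Reagents that add atoms: tributyl(vinyl)stannane, C=C[Sn](CCCC)(CCCC)CCCC
Why: Stille coupling of an aryl bromide on zerovalent palladium; the neutral conditions keep the aryl acetates.

Step 5
Reactants: 7 4-ethenyl-1,3-phenylene diacetate
Product: 9 3-(2,4-diacetoxyphenyl)cyclobutan-1-one, via cyclobutaniminium triflate 8 (not isolated)
Conditions: N,N-dimethylacetamide, Tf2O, 2,4,6-collidine, 1,2-dichloroethane, 80 °C; then H2O, 80 °C
Reagents that add atoms: N,N-dimethylacetamide, CC(=O)N(C)C; water, O
Why: Keteniminium [2+2] cycloaddition with a styrene, regioselective for the 3-aryl cyclobutaniminium salt, which is hydrolysed in the same flask; the ketone is achiral (mirror plane through C1 and C3).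

Step 6
Reactants: 9 3-(2,4-diacetoxyphenyl)cyclobutan-1-one; 4 4-formyl-2-(3-methylbut-2-en-1-yl)phenyl acetate
Product: 10 (2S,3S)-2-{[4-acetoxy-3-(3-methylbut-2-en-1-yl)phenyl](hydroxy)methyl}-3-(2,4-diacetoxyphenyl)cyclobutan-1-one (2,3-trans)
Conditions: (S)-N-(phenylsulfonyl)pyrrolidine-2-carboxamide (20 mol %; its enantiomer if the sense of induction proves opposite), CH2Cl2, rt
Reagents that add atoms: none
Why: Enamine-catalysed desymmetrising aldol addition of a 3-substituted cyclobutanone; the catalyst selects one of the two enantiotopic α-CH2 groups, which fixes the aryl-bearing centre Ce, and the aldehyde adds anti to the 3-aryl group, which sets Cd trans.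

Step 7
Reactants: 10 the aldol adduct
Product: 11 (2S,3S)-2-{[4-acetoxy-3-(3-methylbut-2-en-1-yl)phenyl][(tert-butyldimethylsilyl)oxy]methyl}-3-(2,4-diacetoxyphenyl)cyclobutan-1-one
Conditions: TBSOTf, 2,6-lutidine, CH2Cl2, −78 to 0 °C
Reagents that add atoms: tert-butyldimethylsilyl triflate, CC(C)(C)[Si](C)(C)OS(=O)(=O)C(F)(F)F
Why: Silylation of the β-hydroxy ketone under non-nucleophilic conditions blocks retro-aldol cleavage and keeps Cd non-enolisable toward the aryl side.

Step 8
Reactants: 12 5-bromo-2-methylpent-2-ene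
Product: 13 6-methylhept-5-en-1-yne
Conditions: lithium acetylide–ethylenediamine complex, DMSO, 10 °C to rt
Reagents that add atoms: lithium acetylide ethylenediamine complex, [Li+].[C-]#C.NCCN
Why: SN2 alkylation of lithium acetylide by a primary bromide.

Step 9
Reactants: 11 the silylated cyclobutanone; 13 6-methylhept-5-en-1-yne
Product: 14 (5S,6S)-6-{[4-acetoxy-3-(3-methylbut-2-en-1-yl)phenyl][(tert-butyldimethylsilyl)oxy]methyl}-5-(2,4-diacetoxyphenyl)-3-(4-methylpent-3-en-1-yl)cyclohex-2-en-1-one
Conditions: Ni(cod)2 (10 mol %), PCy3 (20 mol %), toluene, 100 °C, slow addition of 13 by syringe pump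
Reagents that add atoms: none
Why: Proposed new method: the cyclobutanone carbonyl and the alkyne undergo oxidative cyclisation on zerovalent nickel to an oxanickelacyclopentene in which the carbonyl carbon (Cc) is bonded to the unsubstituted alkyne carbon (Cb) and nickel holds the chain-bearing carbon (Ca); strain-driven β-carbon elimination then moves the CH2 carbon (Cf) to nickel, and C(sp3)–C(sp2) reductive elimination forms Cf–Ca. The closest known reaction type is the Ni(cod)2/trialkylphosphine-catalysed insertion of internal alkynes into 3-substituted cyclobutanones; the extension proposed here is to a terminal alkyne and to a cyclobutanone with one branched α-carbon. The six-membered ring is closed by two-carbon ring expansion of the four-membered ketone, a formal [4+2] annulation in which both new bonds go to the former alkyne carbons. No stereocentre is created: Ce is untouched, and Cd, now α to the enone carbonyl, can only settle in the trans (diequatorial) arrangement it already has. Three selectivities are needed: cleavage of the acyl–CH2 bond and not the acyl–CH bond (the primary carbon migrates to nickel and the branched side is shielded by the silyloxybenzyl group), carbonyl-to-CH orientation of the alkyne (hydrogen against alkyl at the two termini), and insertion in preference to alkyne cyclotrimerisation (the alkyne is kept dilute by slow addition).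

Step 10
Reactants: 14 the cyclohexenone
Product: 15 (5,6-trans)-6-{[4-acetoxy-3-(3-methylbut-2-en-1-yl)phenyl][(tert-butyldimethylsilyl)oxy]methyl}-5-(2,4-diacetoxyphenyl)-3-(4-methylpent-3-en-1-yl)cyclohex-2-en-1-ol (C5 and C6 as in 14; C1 carbinol undefined)
Conditions: NaBH4, CeCl3·7H2O, MeOH/THF, −78 °C
Reagents that add atoms: none
Why: Luche 1,2-reduction of the enone in the presence of aryl acetates; the new carbinol centre is ionised in step 14, so its configuration does not matter.

Step 11
Reactants: 16 (2S)-2-(2,4-dihydroxyphenyl)-5,7-dihydroxychroman-4-one (steppogenin)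
Product: 17 (2S)-7-acetoxy-2-(2,4-diacetoxyphenyl)-5-hydroxychroman-4-one
Conditions: Ac2O (3.2 equiv), pyridine, 0 °C
Reagents that add atoms: acetic anhydride, CC(=O)OC(C)=O
Why: Acetylation of the three non-chelated phenols; the 5-OH, hydrogen-bonded to the C4 carbonyl, should stay free under controlled conditions.

Step 12
Reactants: 17 the triacetate
Product: 18 (2S)-2-(2,4-diacetoxyphenyl)-5,7-dihydroxychroman-4-one
Conditions: PhSH, imidazole, N-methylpyrrolidone, 0 °C to rt
Reagents that add atoms: none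
Why: Chemoselective thiolysis of the 7-O-acetate, the most electrophilic aryl ester because it is para to the C4 carbonyl; this is the known selective 7-O-deacylation of peracylated flavonoids.

Step 13
Reactants: 18 the 5,7-diol
Product: 19 (2S)-7-[(tert-butyldimethylsilyl)oxy]-2-(2,4-diacetoxyphenyl)-5-hydroxychroman-4-one
Conditions: TBSCl, imidazole, DMF, rt
Reagents that add atoms: tert-butyldimethylsilyl chloride, CC(C)(C)[Si](C)(C)Cl
Why: Silylation of the free 7-OH while the chelated 5-OH does not react; this leaves C6 as the only ring position ortho to a free phenol and keeps ring A electron-rich.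

Step 14
Reactants: 15 the allylic alcohol; 19 the flavanone nucleophile
Product: 21 (2S)-6-[(1R,5S,6R)-6-{[4-acetoxy-3-(3-methylbut-2-en-1-yl)phenyl][(tert-butyldimethylsilyl)oxy]methyl}-5-(2,4-diacetoxyphenyl)-3-(4-methylpent-3-en-1-yl)cyclohex-2-en-1-yl]-7-[(tert-butyldimethylsilyl)oxy]-2-(2,4-diacetoxyphenyl)-5-hydroxychroman-4-one, via cyclohexenyl cation 20 (not isolated)
Conditions: p-toluenesulfonic acid (10 mol %), MgSO4, CH2Cl2, 0 °C
Reagents that add atoms: none
Why: Cannabidiol-type Friedel–Crafts allylation: the allyl cation is attacked at its secondary terminus (Cc) by C6 of the flavanone (ortho to the only free phenol) on the face anti to the neighbouring Cd substituent, which sets Cc trans to Cd and therefore cis to the aryl group on Ce; all other arenes are deactivated as acetates.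

Step 15
Reactants: 21 the bis-silyl ether
Product: 22 (2S)-6-[(1R,5S,6R)-6-{[4-acetoxy-3-(3-methylbut-2-en-1-yl)phenyl](hydroxy)methyl}-5-(2,4-diacetoxyphenyl)-3-(4-methylpent-3-en-1-yl)cyclohex-2-en-1-yl]-7-[(tert-butyldimethylsilyl)oxy]-2-(2,4-diacetoxyphenyl)-5-hydroxychroman-4-one
Conditions: HF·pyridine, pyridine, THF, 0 °C to rt
Reagents that add atoms: none
Why: Acid-mediated fluoride cleavage removes the alkyl silyl ether, while the more acid-stable aryl silyl ether is expected to survive.

Step 16
Reactants: 22 the benzylic alcohol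
Product: 23 (2S)-6-[(1R,5S,6R)-6-[4-acetoxy-3-(3-methylbut-2-en-1-yl)benzoyl]-5-(2,4-diacetoxyphenyl)-3-(4-methylpent-3-en-1-yl)cyclohex-2-en-1-yl]-7-[(tert-butyldimethylsilyl)oxy]-2-(2,4-diacetoxyphenyl)-5-hydroxychroman-4-one
Conditions: Dess–Martin periodinane, CH2Cl2, 0 °C to rt
Reagents that add atoms: none
Why: Dess–Martin oxidation of the secondary benzylic alcohol to the aryl ketone; the only free phenol is the chelated 5-OH, and Cd (now α to the ketone) already has the thermodynamically preferred all-trans arrangement.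

Step 17
Reactants: 23 the protected ketone
Product: 24 CNP0235243.2, (2S)-6-[(1R,5S,6R)-5-(2,4-dihydroxyphenyl)-6-[4-hydroxy-3-(3-methylbut-2-en-1-yl)benzoyl]-3-(4-methylpent-3-en-1-yl)cyclohex-2-en-1-yl]-2-(2,4-dihydroxyphenyl)-5,7-dihydroxychroman-4-one
Conditions: K2CO3 (30 mol %), degassed MeOH, 0 °C to rt, argon; then pH 5 buffer
Reagents that add atoms: none
Why: Carbonate-catalysed methanolysis removes the five aryl acetates and the aryl silyl ether in one operation; low temperature and a short contact time are chosen to spare the base-sensitive flavanone C2 centre, and any equilibration at Cd leads to the all-trans ketone that is wanted.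

**Compound list**

1 | 4-hydroxybenzaldehyde | O=Cc1ccc(O)cc1 | starting material
2 | 1-bromo-3-methylbut-2-ene | CC(C)=CCBr | starting material
3 | 4-hydroxy-3-(3-methylbut-2-en-1-yl)benzaldehyde | CC(C)=CCc1cc(C=O)ccc1O | intermediate
4 | 4-formyl-2-(3-methylbut-2-en-1-yl)phenyl acetate | CC(C)=CCc1cc(C=O)ccc1OC(C)=O | intermediate
5 | 4-bromobenzene-1,3-diol | Oc1ccc(Br)c(O)c1 | starting material
6 | 4-bromo-1,3-phenylene diacetate | CC(=O)Oc1ccc(Br)c(OC(C)=O)c1 | intermediate
7 | 4-ethenyl-1,3-phenylene diacetate | C=Cc1ccc(OC(C)=O)cc1OC(C)=O | intermediate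
8 | N-[3-(2,4-diacetoxyphenyl)cyclobutylidene]-N-methylmethanaminium triflate | C[N+](C)=C1CC(c2ccc(OC(C)=O)cc2OC(C)=O)C1.[O-]S(=O)(=O)C(F)(F)F | intermediate (not isolated)
9 | 3-(2,4-diacetoxyphenyl)cyclobutan-1-one | O=C1CC(c2ccc(OC(C)=O)cc2OC(C)=O)C1 | intermediate
10 | (2S,3S)-2-{[4-acetoxy-3-(3-methylbut-2-en-1-yl)phenyl](hydroxy)methyl}-3-(2,4-diacetoxyphenyl)cyclobutan-1-one | O=C1[C@H](C(O)c2ccc(OC(C)=O)c(CC=C(C)C)c2)[C@@H](c2ccc(OC(C)=O)cc2OC(C)=O)C1 | intermediate
11 | (2S,3S)-2-{[4-acetoxy-3-(3-methylbut-2-en-1-yl)phenyl][(tert-butyldimethylsilyl)oxy]methyl}-3-(2,4-diacetoxyphenyl)cyclobutan-1-one | O=C1[C@H](C(O[Si](C)(C)C(C)(C)C)c2ccc(OC(C)=O)c(CC=C(C)C)c2)[C@@H](c2ccc(OC(C)=O)cc2OC(C)=O)C1 | intermediate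
12 | 5-bromo-2-methylpent-2-ene | CC(C)=CCCBr | starting material
13 | 6-methylhept-5-en-1-yne | C#CCCC=C(C)C | intermediate
14 | (5S,6S)-6-{[4-acetoxy-3-(3-methylbut-2-en-1-yl)phenyl][(tert-butyldimethylsilyl)oxy]methyl}-5-(2,4-diacetoxyphenyl)-3-(4-methylpent-3-en-1-yl)cyclohex-2-en-1-one | CC(C)=CCCC1=CC(=O)[C@H](C(O[Si](C)(C)C(C)(C)C)c2ccc(OC(C)=O)c(CC=C(C)C)c2)[C@@H](c2ccc(OC(C)=O)cc2OC(C)=O)C1 | intermediate
15 | corresponding cyclohex-2-en-1-ol (5,6-trans as in 14; C1 undefined) | CC(C)=CCCC1=CC(O)[C@H](C(O[Si](C)(C)C(C)(C)C)c2ccc(OC(C)=O)c(CC=C(C)C)c2)[C@@H](c2ccc(OC(C)=O)cc2OC(C)=O)C1 | intermediate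
16 | (2S)-steppogenin | O=C1C[C@@H](c2ccc(O)cc2O)Oc2cc(O)cc(O)c12 | starting material
17 | (2S)-7-acetoxy-2-(2,4-diacetoxyphenyl)-5-hydroxychroman-4-one | O=C1C[C@@H](c2ccc(OC(C)=O)cc2OC(C)=O)Oc2cc(OC(C)=O)cc(O)c12 | intermediate
18 | (2S)-2-(2,4-diacetoxyphenyl)-5,7-dihydroxychroman-4-one | O=C1C[C@@H](c2ccc(OC(C)=O)cc2OC(C)=O)Oc2cc(O)cc(O)c12 | intermediate
19 | (2S)-7-[(tert-butyldimethylsilyl)oxy]-2-(2,4-diacetoxyphenyl)-5-hydroxychroman-4-one | O=C1C[C@@H](c2ccc(OC(C)=O)cc2OC(C)=O)Oc2cc(O[Si](C)(C)C(C)(C)C)cc(O)c12 | intermediate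
20 | cyclohexenyl (allyl) cation from 15, one resonance form | CC(C)=CCCC1=C[CH+][C@H](C(O[Si](C)(C)C(C)(C)C)c2ccc(OC(C)=O)c(CC=C(C)C)c2)[C@@H](c2ccc(OC(C)=O)cc2OC(C)=O)C1 | intermediate (not isolated)
21 | Friedel–Crafts product, bis-silyl ether (name in step 14) | CC(C)=CCCC1=C[C@@H](c2c(O[Si](C)(C)C(C)(C)C)cc3c(c2O)C(=O)C[C@@H](c2ccc(OC(C)=O)cc2OC(C)=O)O3)[C@H](C(O[Si](C)(C)C(C)(C)C)c2ccc(OC(C)=O)c(CC=C(C)C)c2)[C@@H](c2ccc(OC(C)=O)cc2OC(C)=O)C1 | intermediate
22 | benzylic alcohol (name in step 15) | CC(C)=CCCC1=C[C@@H](c2c(O[Si](C)(C)C(C)(C)C)cc3c(c2O)C(=O)C[C@@H](c2ccc(OC(C)=O)cc2OC(C)=O)O3)[C@H](C(O)c2ccc(OC(C)=O)c(CC=C(C)C)c2)[C@@H](c2ccc(OC(C)=O)cc2OC(C)=O)C1 | intermediate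
23 | protected ketone (name in step 16) | CC(C)=CCCC1=C[C@@H](c2c(O[Si](C)(C)C(C)(C)C)cc3c(c2O)C(=O)C[C@@H](c2ccc(OC(C)=O)cc2OC(C)=O)O3)[C@H](C(=O)c2ccc(OC(C)=O)c(CC=C(C)C)c2)[C@@H](c2ccc(OC(C)=O)cc2OC(C)=O)C1 | intermediate
24 | CNP0235243.2 (name in step 17) | CC(C)=CCCC1=C[C@@H](c2c(O)cc3c(c2O)C(=O)C[C@@H](c2ccc(O)cc2O)O3)[C@H](C(=O)c2ccc(O)c(CC=C(C)C)c2)[C@@H](c2ccc(O)cc2O)C1 | target

**Step count**

Total steps: 17. Longest linear sequence: 11 steps (steps 3, 4, 5, 6, 7, 9, 10, 14, 15, 16, 17, from 5 to 24).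

**Steps most likely to fail**

Step 9 (proposed new method). What may go wrong: cyclotrimerisation or oligomerisation of the terminal alkyne on nickel faster than its insertion, cleavage of the branched acyl–carbon bond in place of the acyl–CH2 bond, insertion of nickel into an aryl acetate C–O bond, or β-elimination of the silyloxy group.

Fallback (Diels–Alder route, known chemistry), setting out from 4 and 6 and returning at 23: aldehyde 4 is treated with vinylmagnesium bromide at −78 °C to give 1-[4-acetoxy-3-(3-methylbut-2-en-1-yl)phenyl]prop-2-en-1-ol F1, which MnO2 oxidises to the aryl vinyl ketone F2. Heck coupling of F2 with bromide 6 (Pd(OAc)2, P(o-tol)3, Et3N) gives the (E)-chalcone F3. Commercial citral is converted with TBSOTf/Et3N into the cross-conjugated silyl dienol ether F4. Thermal Diels–Alder reaction of F3 with F4 should give the racemic trans cyclohexenyl silyl ether F5, which already carries the aryl ketone. Ionisation of F5 with BF3·OEt2 in the presence of 19 should give 23 together with the mirror-image-cyclohexene diastereomer F6; the two are separated by chromatography, so the flavanone centre serves as the resolving element.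

Step 14. What may go wrong: attack of the allyl cation at C8 or at oxygen of the flavanone, elimination of the cation to dienes, or acid-induced ether formation between a phenol and the ring alkene.

Fallback (sets out from 19 and 15, returns at 21): 19 is iodinated ortho to the free 5-OH with benzyltrimethylammonium dichloroiodate/CaCO3 to give the 6-iodoflavanone F7. Alcohol 15 is acetylated (Ac2O, pyridine, DMAP) to the allylic acetate F8. A nickel-catalysed reductive cross-electrophile coupling (NiBr2·glyme, 4,4'-di-tert-butyl-2,2'-bipyridine, Zn, DMA) should then join the aryl iodide to the less hindered allyl terminus, anti to the neighbouring substituent, to give 21.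

Step 6. What may go wrong: slow enamine turnover with this only moderately electrophilic aldehyde, poor discrimination of the enantiotopic α-methylene groups, or aminolysis of the aryl acetates by the catalyst.

Fallback (sets out from 9, returns at 10): enantioselective deprotonation of 9 with one equivalent of a chiral lithium amide (lithium bis[(R)-1-phenylethyl]amide or its enantiomer, TMSCl in situ, THF, −100 °C), where the strained ketone should be deprotonated faster than the aryl acetates, gives the (S)-configured silyl enol ether F9. A Mukaiyama aldol addition of F9 to 4 (BF3·OEt2, CH2Cl2, −78 °C), anti to the aryl group, should then give 10.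

Further compounds
F1 | step 9 | 1-[4-acetoxy-3-(3-methylbut-2-en-1-yl)phenyl]prop-2-en-1-ol (racemic) | C=CC(O)c1ccc(OC(C)=O)c(CC=C(C)C)c1
F2 | step 9 | 4-acryloyl-2-(3-methylbut-2-en-1-yl)phenyl acetate | C=CC(=O)c1ccc(OC(C)=O)c(CC=C(C)C)c1
F3 | step 9 | (E)-1-[4-acetoxy-3-(3-methylbut-2-en-1-yl)phenyl]-3-(2,4-diacetoxyphenyl)prop-2-en-1-one | CC(=O)Oc1ccc(/C=C/C(=O)c2ccc(OC(C)=O)c(CC=C(C)C)c2)c(OC(C)=O)c1
F4 | step 9 | tert-butyl(dimethyl){[(1E)-7-methyl-3-methylideneocta-1,6-dien-1-yl]oxy}silane | CC(C)=CCCC(=C)/C=C/O[Si](C)(C)C(C)(C)C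
F5 | step 9 | trans-6-[4-acetoxy-3-(3-methylbut-2-en-1-yl)benzoyl]-1-[(tert-butyldimethylsilyl)oxy]-5-(2,4-diacetoxyphenyl)-3-(4-methylpent-3-en-1-yl)cyclohex-2-ene (racemic; one enantiomer drawn) | CC(C)=CCCC1=CC(O[Si](C)(C)C(C)(C)C)[C@H](C(=O)c2ccc(OC(C)=O)c(CC=C(C)C)c2)[C@@H](c2ccc(OC(C)=O)cc2OC(C)=O)C1
F6 | step 9 | diastereomer of 23 with the (1S,5R,6S) cyclohexene | CC(C)=CCCC1=C[C@H](c2c(O[Si](C)(C)C(C)(C)C)cc3c(c2O)C(=O)C[C@@H](c2ccc(OC(C)=O)cc2OC(C)=O)O3)[C@@H](C(=O)c2ccc(OC(C)=O)c(CC=C(C)C)c2)[C@H](c2ccc(OC(C)=O)cc2OC(C)=O)C1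
F7 | step 14 | (2S)-7-[(tert-butyldimethylsilyl)oxy]-2-(2,4-diacetoxyphenyl)-5-hydroxy-6-iodochroman-4-one | O=C1C[C@@H](c2ccc(OC(C)=O)cc2OC(C)=O)Oc2cc(O[Si](C)(C)C(C)(C)C)c(I)c(O)c12
F8 | step 14 | allylic acetate of 15 (5,6-trans as in 14; C1 undefined) | CC(C)=CCCC1=CC(OC(C)=O)[C@H](C(O[Si](C)(C)C(C)(C)C)c2ccc(OC(C)=O)c(CC=C(C)C)c2)[C@@H](c2ccc(OC(C)=O)cc2OC(C)=O)C1
F9 | step 6 | (S)-4-{3-[(trimethylsilyl)oxy]cyclobut-2-en-1-yl}-1,3-phenylene diacetate | C[Si](C)(C)OC1=C[C@@H](c2ccc(OC(C)=O)cc2OC(C)=O)C1
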